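**Retrosynthetic overview**

- The oleate ester is made last from oleic acid and the free diterpenol; the (Z)-alkene of the acid and both (E)-alkenes of the chain are bought (oleic acid, geraniol).
- The chain is cut between C8 and C9 of the nonadienyl unit: alkylation of (S)-α-cyclogeranyl phenyl sulfone with an (2E,6E)-8-bromogeranyl silyl ether, then reductive desulfonylation.
- Key disconnection: the cyclohexene bond between the vinylic CH (C3) and the adjacent allylic CH2 (C4), made from a 2,3-dihydrofuran (atoms O1, C2H2, C3H, C4(CH3)=C5H). Its enol-ether bond O1–C5 (not in the target) is the alkenyl electrophile, the ring holds O1 cis to the stereocentre C3 across C4=C5, and the 1,1-dimethylallyl group on C3 becomes the alkyl nucleophile by hydroboration. The expelled oxygen remains as the CH2OH handle for the chain.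
- The dihydrofuran comes from a β-substituted butyrolactone (α-methylation, half-reduction, dehydration); its stereocentre is set by Evans alkylation of the imide of 3,3-dimethylpent-4-enoic acid with tert-butyl bromoacetate.
- Ring order: butyrolactone/dihydrofuran (temporary, steps 3–6), then the cyclohexene (step 7, closed as the heterocycle opens); no other ring is built.

Key step: step 7

Assumption: the configuration at the methyl-bearing carbon of 9–11, at the anomeric carbon of 10 and 11 and at the sulfone-bearing carbon of 21 is inconsequential because steps 6 and 14 erase these centres, so they are drawn as the expected major isomer or left undefined.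

**Route**

Step 1
Reactants: 1 3,3-dimethylpent-4-enoic acid; 2 (R)-4-benzyl-1,3-oxazolidin-2-one
Product: 4 (4R)-4-benzyl-3-(3,3-dimethylpent-4-enoyl)-1,3-oxazolidin-2-one, via mixed pivalic anhydride 3 (not isolated)
Conditions: t-BuCOCl, Et3N, THF, −20 °C; then LiCl, 2, −20 °C → rt
Reagents that add atoms: none
Why: N-acylation of the oxazolidinone through the mixed anhydride, which should be attacked at the less hindered non-pivaloyl carbonyl; no stereocentre is formed.

Step 2
Reactants: 4 (4R)-4-benzyl-3-(3,3-dimethylpent-4-enoyl)-1,3-oxazolidin-2-one; 5 tert-butyl bromoacetate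
Product: 6 tert-butyl (3R)-3-{[(4R)-4-benzyl-2-oxo-1,3-oxazolidin-3-yl]carbonyl}-4,4-dimethylhex-5-enoate
Conditions: NaN(SiMe3)2, THF, −78 °C; then 5, −78 → −40 °C
Reagents that add atoms: none
Why: Evans alkylation, in which the chelated (Z)-sodium enolate should be alkylated on the face away from the benzyl group, so that the (R)-auxiliary sets the new centre (the future ring stereocentre) as R.

Step 3
Reactants: 6 tert-butyl (3R)-3-{[(4R)-4-benzyl-2-oxo-1,3-oxazolidin-3-yl]carbonyl}-4,4-dimethylhex-5-enoate
Product: 8 (4R)-4-(2-methylbut-3-en-2-yl)oxolan-2-one, via hydroxy ester 7 (not isolated)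
Conditions: LiBH4, MeOH (1 equiv), Et2O, 0 °C; then p-TsOH·H2O (cat.), toluene, 60 °C
Reagents that add atoms: none
Why: Reductive removal of the auxiliary (the imide carbonyl is reduced in preference to the tert-butyl ester) followed by acid-catalysed lactonisation with loss of tert-butanol; the stereocentre is not touched.

Step 4
Reactants: 8 (4R)-4-(2-methylbut-3-en-2-yl)oxolan-2-one
Product: 9 (3S,4R)-3-methyl-4-(2-methylbut-3-en-2-yl)oxolan-2-one
Conditions: LiN(i-Pr)2, THF, −78 °C; then MeI, −78 → −40 °C
Reagents that add atoms: iodomethane, CI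
Why: Lactone enolate alkylation, in which the methyl group should enter trans to the bulky β-substituent; this new centre is erased again in step 6.

Step 5
Reactants: 9 (3S,4R)-3-methyl-4-(2-methylbut-3-en-2-yl)oxolan-2-one
Product: 10 (3S,4R)-3-methyl-4-(2-methylbut-3-en-2-yl)oxolan-2-ol (anomer mixture)
Conditions: i-Bu2AlH, CH2Cl2, −78 °C; aq. potassium sodium tartrate
Reagents that add atoms: none
Why: Half-reduction of a lactone to the lactol, which stops at the stable aluminium acetal at low temperature and leaves the vinyl group untouched.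

Step 6
Reactants: 10 (3S,4R)-3-methyl-4-(2-methylbut-3-en-2-yl)oxolan-2-ol
Product: 12 (3S)-4-methyl-3-(2-methylbut-3-en-2-yl)-2,3-dihydrofuran, via anomeric mesylate 11 (not isolated)
Conditions: MsCl, Et3N, CH2Cl2, −30 °C → reflux
Reagents that add atoms: none
Why: Lactol dehydration by mesylation and base-induced elimination between the anomeric carbon and the methyl-bearing carbon (the only β-hydrogen), which should give the trisubstituted cyclic enol ether without involving the allylic stereocentre.

Step 7
Reactants: 12 (3S)-4-methyl-3-(2-methylbut-3-en-2-yl)-2,3-dihydrofuran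
Product: 14 [(1S)-2,6,6-trimethylcyclohex-2-en-1-yl]methanol, via B-alkyl-9-BBN adduct 13 (not isolated)
Conditions: 9-BBN (1.1 equiv), THF, 0 °C → rt; then Ni(cod)2 (10 mol %), IPr·HCl (20 mol %), CsF (4 equiv), i-Pr2O, 90 °C; then NaOH, H2O2, 0 °C
Reagents that add atoms: none
Why: Proposed new method: 9-BBN should add chemoselectively and anti-Markovnikov to the monosubstituted vinyl group (the trisubstituted enol ether reacts far more slowly), and after fluoride activation the zerovalent nickel–carbene catalyst is expected to insert, with Lewis-acid assistance from boron and caesium, into the vinylic C5–O1 bond of the dihydrofuran with retention, take over the primary alkyl group from boron and close the carbocycle by C(sp2)–C(sp3) reductive elimination; the closest known reaction type is the nickel-catalysed Suzuki–Miyaura alkylation of enol ethers with B-alkyl-9-BBN reagents through C–O cleavage, together with the stereoretentive nickel-catalysed ring opening of 2,3-dihydrofurans by Grignard reagents, here run intramolecularly. The six-membered ring closes by reductive elimination from a seven-membered nickelacycle (formally a vinylic substitution in which the double bond lies inside the new ring), helped by the gem-dimethyl group, while the five-membered heterocycle opens in the same event. No new stereocentre is formed: the allylic stereocentre from step 2 is a spectator, and the double bond stays where the enol ether had it, necessarily cis within the new ring. The step needs C(sp2)–O over C(sp3)–O insertion and reductive elimination over β-hydride elimination; the first should be secured by π-coordination of nickel to the enol ether, the second by the bulky carbene ligand and the cyclic alkyl–alkenyl divalent nickel intermediate. The released alkoxide ends on boron, and the oxidative work-up frees the primary alcohol.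

Step 8
Reactants: 14 [(1S)-2,6,6-trimethylcyclohex-2-en-1-yl]methanol
Product: 15 phenyl {[(1S)-2,6,6-trimethylcyclohex-2-en-1-yl]methyl} sulfide
Conditions: PhSSPh, n-Bu3P, pyridine, rt → 50 °C
Reagents that add atoms: diphenyl disulfide, c1ccccc1SSc1ccccc1
Why: Hata (Mitsunobu-type) thioetherification, in which thiophenolate displaces the alkoxyphosphonium group at the primary carbon and the adjacent stereocentre is not touched.

Step 9
Reactants: 15 phenyl {[(1S)-2,6,6-trimethylcyclohex-2-en-1-yl]methyl} sulfide
Product: 16 phenyl {[(1S)-2,6,6-trimethylcyclohex-2-en-1-yl]methyl} sulfone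
Conditions: (NH4)6Mo7O24·4H2O (10 mol %), 30% aq. H2O2, EtOH, 0 °C → rt
Reagents that add atoms: hydrogen peroxide, OO
Why: Molybdate-catalysed sulfide-to-sulfone oxidation, which should be chemoselective for sulfur over the unactivated trisubstituted ring alkene.

Step 10
Reactants: 17 geraniol
Product: 18 tert-butyl{[(2E)-3,7-dimethylocta-2,6-dien-1-yl]oxy}dimethylsilane
Conditions: TBSCl, imidazole, CH2Cl2, rt
Reagents that add atoms: tert-butyldimethylsilyl chloride, CC(C)(C)[Si](C)(C)Cl
Why: Standard silylation of a primary allylic alcohol, giving a group that survives the carbanion and amalgam steps.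

Step 11
Reactants: 18 tert-butyl{[(2E)-3,7-dimethylocta-2,6-dien-1-yl]oxy}dimethylsilane
Product: 19 (2E,6E)-8-{[tert-butyl(dimethyl)silyl]oxy}-2,6-dimethylocta-2,6-dien-1-ol
Conditions: SeO2 (0.1 equiv), t-BuOOH (3 equiv), salicylic acid (0.1 equiv), CH2Cl2, rt
Reagents that add atoms: selenium dioxide (catalytic oxygen carrier), O=[Se]=O; tert-butyl hydroperoxide (terminal oxidant), CC(C)(C)OO
Why: Selenium dioxide allylic oxidation (ene reaction then [2,3]-shift), which is selective for the (E)-methyl group of the distal, more electron-rich trisubstituted alkene and so should give the (E)-allylic alcohol.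

Step 12
Reactants: 19 (2E,6E)-8-{[tert-butyl(dimethyl)silyl]oxy}-2,6-dimethylocta-2,6-dien-1-ol
Product: 20 {[(2E,6E)-8-bromo-3,7-dimethylocta-2,6-dien-1-yl]oxy}(tert-butyl)dimethylsilane
Conditions: CBr4, PPh3, CH2Cl2, −20 °C
Reagents that add atoms: carbon tetrabromide, BrC(Br)(Br)Br
Why: Appel reaction, which should convert the primary allylic alcohol into the bromide under near-neutral conditions without allylic transposition or loss of alkene geometry.

Step 13
Reactants: 16 phenyl {[(1S)-2,6,6-trimethylcyclohex-2-en-1-yl]methyl} sulfone; 20 {[(2E,6E)-8-bromo-3,7-dimethylocta-2,6-dien-1-yl]oxy}(tert-butyl)dimethylsilane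
Product: 21 tert-butyl(dimethyl){[(2E,6E)-3,7-dimethyl-9-(phenylsulfonyl)-9-[(1S)-2,6,6-trimethylcyclohex-2-en-1-yl]nona-2,6-dien-1-yl]oxy}silane (epimers at C9)
Conditions: n-BuLi, THF/HMPA, −78 °C; then 20, −78 → −20 °C
Reagents that add atoms: none
Why: Julia-type alkylation of the α-sulfonyl carbanion with the primary allylic bromide (direct SN2), which joins the two fragments; the sulfone-bearing centre forms as a mixture and is removed in step 14.

Step 14
Reactants: 21 tert-butyl(dimethyl){[(2E,6E)-3,7-dimethyl-9-(phenylsulfonyl)-9-[(1S)-2,6,6-trimethylcyclohex-2-en-1-yl]nona-2,6-dien-1-yl]oxy}silane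
Product: 22 tert-butyl(dimethyl){[(2E,6E)-3,7-dimethyl-9-[(1S)-2,6,6-trimethylcyclohex-2-en-1-yl]nona-2,6-dien-1-yl]oxy}silane
Conditions: Na/Hg (6%), Na2HPO4, MeOH/THF, −20 °C
Reagents that add atoms: none
Why: Reductive desulfonylation by electron transfer and protonation; the sulfone is homoallylic to both neighbouring alkenes, so no double-bond shift is expected.

Step 15
Reactants: 22 tert-butyl(dimethyl){[(2E,6E)-3,7-dimethyl-9-[(1S)-2,6,6-trimethylcyclohex-2-en-1-yl]nona-2,6-dien-1-yl]oxy}silane
Product: 23 (2E,6E)-3,7-dimethyl-9-[(1S)-2,6,6-trimethylcyclohex-2-en-1-yl]nona-2,6-dien-1-ol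
Conditions: Bu4NF, THF, 0 °C → rt
Reagents that add atoms: none
Why: Fluoride-mediated cleavage of the silyl ether, driven by the Si–F bond, which should leave all three alkenes untouched.

Step 16
Reactants: 23 (2E,6E)-3,7-dimethyl-9-[(1S)-2,6,6-trimethylcyclohex-2-en-1-yl]nona-2,6-dien-1-ol; 24 oleic acid
Product: 25 (2E,6E)-3,7-dimethyl-9-[(1S)-2,6,6-trimethylcyclohex-2-en-1-yl]nona-2,6-dien-1-yl (9Z)-octadec-9-enoate
Conditions: EDC·HCl, DMAP (cat.), CH2Cl2, 0 °C → rt
Reagents that add atoms: none
Why: Steglich esterification through the acylpyridinium species, mild enough to keep the (Z)-alkene of the acid and the allylic ester free of isomerisation.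

**Compound list**

1 | 3,3-dimethylpent-4-enoic acid | C=CC(C)(C)CC(=O)O | starting material
2 | (R)-4-benzyl-1,3-oxazolidin-2-one | O=C1N[C@H](Cc2ccccc2)CO1 | starting material
3 | 3,3-dimethylpent-4-enoic pivalic anhydride (not isolated) | C=CC(C)(C)CC(=O)OC(=O)C(C)(C)C | intermediate
4 | (4R)-4-benzyl-3-(3,3-dimethylpent-4-enoyl)-1,3-oxazolidin-2-one | C=CC(C)(C)CC(=O)N1C(=O)OC[C@H]1Cc1ccccc1 | intermediate
5 | tert-butyl bromoacetate | CC(C)(C)OC(=O)CBr | starting material
6 | tert-butyl (3R)-3-{[(4R)-4-benzyl-2-oxo-1,3-oxazolidin-3-yl]carbonyl}-4,4-dimethylhex-5-enoate | C=CC(C)(C)[C@@H](CC(=O)OC(C)(C)C)C(=O)N1C(=O)OC[C@H]1Cc1ccccc1 | intermediate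
7 | tert-butyl (3R)-3-(hydroxymethyl)-4,4-dimethylhex-5-enoate (not isolated) | C=CC(C)(C)[C@@H](CC(=O)OC(C)(C)C)CO | intermediate
8 | (4R)-4-(2-methylbut-3-en-2-yl)oxolan-2-one | C=CC(C)(C)[C@H]1CC(=O)OC1 | intermediate
9 | (3S,4R)-3-methyl-4-(2-methylbut-3-en-2-yl)oxolan-2-one | O1C(=O)[C@@H](C)[C@H](C(C)(C)C=C)C1 | intermediate
10 | (3S,4R)-3-methyl-4-(2-methylbut-3-en-2-yl)oxolan-2-ol (anomer mixture) | O1C(O)[C@@H](C)[C@H](C(C)(C)C=C)C1 | intermediate
11 | (3S,4R)-3-methyl-4-(2-methylbut-3-en-2-yl)oxolan-2-yl methanesulfonate (not isolated) | O1C(OS(C)(=O)=O)[C@@H](C)[C@H](C(C)(C)C=C)C1 | intermediate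
12 | (3S)-4-methyl-3-(2-methylbut-3-en-2-yl)-2,3-dihydrofuran | O1C=C(C)[C@H](C(C)(C)C=C)C1 | intermediate
13 | 9-{3-methyl-3-[(3S)-4-methyl-2,3-dihydrofuran-3-yl]butyl}-9-borabicyclo[3.3.1]nonane (not isolated) | O1C=C(C)[C@H](C(C)(C)CCB2C3CCCC2CCC3)C1 | intermediate
14 | [(1S)-2,6,6-trimethylcyclohex-2-en-1-yl]methanol ((S)-α-cyclogeraniol) | OC[C@@H]1C(C)=CCCC1(C)C | intermediate
15 | phenyl {[(1S)-2,6,6-trimethylcyclohex-2-en-1-yl]methyl} sulfide | c1ccccc1SC[C@@H]1C(C)=CCCC1(C)C | intermediate
16 | phenyl {[(1S)-2,6,6-trimethylcyclohex-2-en-1-yl]methyl} sulfone | O=S(=O)(c1ccccc1)C[C@@H]1C(C)=CCCC1(C)C | intermediate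
17 | geraniol | CC(C)=CCC/C(C)=C/CO | starting material
18 | tert-butyl{[(2E)-3,7-dimethylocta-2,6-dien-1-yl]oxy}dimethylsilane | CC(C)=CCC/C(C)=C/CO[Si](C)(C)C(C)(C)C | intermediate
19 | (2E,6E)-8-{[tert-butyl(dimethyl)silyl]oxy}-2,6-dimethylocta-2,6-dien-1-ol | OC/C(C)=C/CC/C(C)=C/CO[Si](C)(C)C(C)(C)C | intermediate
20 | {[(2E,6E)-8-bromo-3,7-dimethylocta-2,6-dien-1-yl]oxy}(tert-butyl)dimethylsilane | BrC/C(C)=C/CC/C(C)=C/CO[Si](C)(C)C(C)(C)C | intermediate
21 | tert-butyl(dimethyl){[(2E,6E)-3,7-dimethyl-9-(phenylsulfonyl)-9-[(1S)-2,6,6-trimethylcyclohex-2-en-1-yl]nona-2,6-dien-1-yl]oxy}silane (epimers at C9) | CC(C)(C)[Si](C)(C)OC/C=C(\C)CC/C=C(\C)CC(S(=O)(=O)c1ccccc1)[C@@H]1C(C)=CCCC1(C)C | intermediate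
22 | tert-butyl(dimethyl){[(2E,6E)-3,7-dimethyl-9-[(1S)-2,6,6-trimethylcyclohex-2-en-1-yl]nona-2,6-dien-1-yl]oxy}silane | CC(C)(C)[Si](C)(C)OC/C=C(\C)CC/C=C(\C)CC[C@@H]1C(C)=CCCC1(C)C | intermediate
23 | (2E,6E)-3,7-dimethyl-9-[(1S)-2,6,6-trimethylcyclohex-2-en-1-yl]nona-2,6-dien-1-ol | OC/C=C(\C)CC/C=C(\C)CC[C@@H]1C(C)=CCCC1(C)C | intermediate
24 | oleic acid | CCCCCCCC/C=C\CCCCCCCC(=O)O | starting material
25 | (2E,6E)-3,7-dimethyl-9-[(1S)-2,6,6-trimethylcyclohex-2-en-1-yl]nona-2,6-dien-1-yl (9Z)-octadec-9-enoate | CCCCCCCC/C=C\CCCCCCCC(=O)OC/C=C(\C)CC/C=C(\C)CC[C@@H]1C(C)=CCCC1(C)C | target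

**Step count**

Total step count: 16. Longest linear sequence: 13 (steps 1–9, then 13–16); the side-chain fragment (steps 10–12) joins at step 13.

**Steps most likely to fail**

1. Step 7 (proposed new method). What may go wrong: the nickel catalyst may not insert into the enol-ether C–O bond, or the alkylnickel intermediate may undergo β-hydride elimination, giving simple reduction and a nickel hydride that could move the ring double bond. The fallback uses known chemistry, sets out from 9 and comes back at 14, and still makes the same ring bond.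
   - Hydroboration of 9 (9-BBN, THF; NaBO3·4H2O) should give (3S,4R)-4-(4-hydroxy-2-methylbutan-2-yl)-3-methyloxolan-2-one F1.
   - I2, PPh3 and imidazole should convert it into (3S,4R)-4-(4-iodo-2-methylbutan-2-yl)-3-methyloxolan-2-one F2.
   - SmI2 with catalytic Fe(dbm)3 in THF should then bring about intramolecular nucleophilic acyl substitution of the lactone by the alkylsamarium, closing the carbocycle and releasing (3R)-3-(hydroxymethyl)-2,4,4-trimethylcyclohexan-1-one F3 (2-epimers).
   - Silylation (TBSCl, imidazole) should give (3R)-3-{[tert-butyl(dimethyl)silyl]oxymethyl}-2,4,4-trimethylcyclohexan-1-one F4.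
   - Thermodynamic enol triflation toward the methyl-bearing carbon (Tf2O, 2,6-di-tert-butyl-4-methylpyridine, CH2Cl2) should give (3S)-3-{[tert-butyl(dimethyl)silyl]oxymethyl}-2,4,4-trimethylcyclohex-1-en-1-yl trifluoromethanesulfonate F5; any regioisomeric triflate would be separated here.
   - Palladium-catalysed formate reduction (Pd(OAc)2, PPh3, Bu3N, HCO2H, DMF, 60 °C) should give tert-butyl(dimethyl){[(1S)-2,6,6-trimethylcyclohex-2-en-1-yl]methoxy}silane F6, and Bu4NF then returns 14.

2. Step 2. What may go wrong: C-alkylation of the congested enolate (next to a quaternary carbon) may be so slow that the enolate decomposes by loss of the auxiliary before it is alkylated. The fallback replaces the auxiliary alkylation by enamine catalysis, sets out from 1 and comes back at 8.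
   - Reduction of 1 (LiAlH4, Et2O) should give 3,3-dimethylpent-4-en-1-ol F7, and Swern oxidation should give 3,3-dimethylpent-4-enal F8.
   - Enamine-catalysed Michael addition to nitroethylene ((R)-α,α-diphenylprolinol trimethylsilyl ether, 3-nitrobenzoic acid, toluene, 0 °C) should give (2R)-2-(2-methylbut-3-en-2-yl)-4-nitrobutanal F9; the (R) catalyst is chosen because the usual shielding model predicts the (S) aldehyde from its antipode.
   - Immediate reduction (NaBH4, MeOH, 0 °C) should give (2R)-2-(2-methylbut-3-en-2-yl)-4-nitrobutan-1-ol F10.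
   - Nitrite-mediated oxidation of the primary nitro group to the carboxylic acid (NaNO2, AcOH, DMSO, 35 °C) with spontaneous lactonisation should return 8.

3. Step 6. What may go wrong: elimination of the anomeric mesylate needs removal of a tertiary hydrogen and may be incomplete, and the volatile, acid-sensitive enol ether may hydrate or oligomerise during the reaction and isolation. The fallback replaces the base-induced elimination by a thermal syn-elimination, sets out from 10 and comes back at 12.
   - Thioacetalisation (PhSH, BF3·OEt2, CH2Cl2, −20 °C) should give (3S,4R)-3-methyl-4-(2-methylbut-3-en-2-yl)-2-(phenylsulfanyl)oxolane F11.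
   - Oxidation at sulfur (m-CPBA, 1 equiv, CH2Cl2, −78 °C) should give (3S,4R)-3-methyl-4-(2-methylbut-3-en-2-yl)-2-(phenylsulfinyl)oxolane F12.
   - Heating in toluene with i-Pr2NEt should expel the sulfenic acid through the syn β-hydrogen on the methyl-bearing carbon and give 12.

**Further compounds**

F1 | step 7 | (3S,4R)-4-(4-hydroxy-2-methylbutan-2-yl)-3-methyloxolan-2-one | O1C(=O)[C@@H](C)[C@H](C(C)(C)CCO)C1
F2 | step 7 | (3S,4R)-4-(4-iodo-2-methylbutan-2-yl)-3-methyloxolan-2-one | O1C(=O)[C@@H](C)[C@H](C(C)(C)CCI)C1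
F3 | step 7 | (3R)-3-(hydroxymethyl)-2,4,4-trimethylcyclohexan-1-one | OC[C@@H]1C(C)C(=O)CCC1(C)C
F4 | step 7 | (3R)-3-{[tert-butyl(dimethyl)silyl]oxymethyl}-2,4,4-trimethylcyclohexan-1-one | CC(C)(C)[Si](C)(C)OC[C@@H]1C(C)C(=O)CCC1(C)C
F5 | step 7 | (3S)-3-{[tert-butyl(dimethyl)silyl]oxymethyl}-2,4,4-trimethylcyclohex-1-en-1-yl trifluoromethanesulfonate | CC(C)(C)[Si](C)(C)OC[C@@H]1C(C)=C(OS(=O)(=O)C(F)(F)F)CCC1(C)C
F6 | step 7 | tert-butyl(dimethyl){[(1S)-2,6,6-trimethylcyclohex-2-en-1-yl]methoxy}silane | CC(C)(C)[Si](C)(C)OC[C@@H]1C(C)=CCCC1(C)C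
F7 | step 2 | 3,3-dimethylpent-4-en-1-ol | C=CC(C)(C)CCO
F8 | step 2 | 3,3-dimethylpent-4-enal | C=CC(C)(C)CC=O
F9 | step 2 | (2R)-2-(2-methylbut-3-en-2-yl)-4-nitrobutanal | O=C[C@@H](C(C)(C)C=C)CC[N+](=O)[O-]
F10 | step 2 | (2R)-2-(2-methylbut-3-en-2-yl)-4-nitrobutan-1-ol | OC[C@@H](C(C)(C)C=C)CC[N+](=O)[O-]
F11 | step 6 | (3S,4R)-3-methyl-4-(2-methylbut-3-en-2-yl)-2-(phenylsulfanyl)oxolane | O1C(Sc2ccccc2)[C@@H](C)[C@H](C(C)(C)C=C)C1
F12 | step 6 | (3S,4R)-3-methyl-4-(2-methylbut-3-en-2-yl)-2-(phenylsulfinyl)oxolane | O1C(S(=O)c2ccccc2)[C@@H](C)[C@H](C(C)(C)C=C)C1
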